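**Retrosynthetic overview**

1. The target is (−)-epicatechin 3-O-gallate (upper unit, rings A/C/B, unprimed flavan numbering) joined C4β→C8' to (−)-epigallocatechin 3-O-gallate (lower unit, rings D/F/E, primed numbering).
2. Last disconnections: the fifteen benzyl ethers (hydrogenolysis), then the C4–C8' bond, made by Friedel–Crafts union of a C4-activated, perbenzylated epicatechin gallate (from natural (−)-epicatechin) with perbenzylated epigallocatechin gallate.
3. The lower unit is built de novo: pyran ring F is closed by ring-closing metathesis that forms C3'=C4' between a styrene on ring D and a 1-(galloyloxy)vinyl group; hydrogenation anti to ring E then sets C3'.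
4. Enabling feature: in ring F the gallate-bearing C3' is bonded to C4', the benzylic carbon on ring D ortho to O1'. One oxidation level up, this pair is the enol-ester double bond of a 2H-chromen-3-yl gallate. C2' (from a Mitsunobu inversion of a propargylic alcohol) stays sp3 throughout.
5. Ring order: rings A, B, C come with epicatechin and rings D, E with the aromatic building blocks; ring F is the only ring made, before the two halves are joined.

Key step: step 6

Remark: 2,4,6-trihydroxybenzaldehyde, 3,4,5-tris(benzyloxy)benzaldehyde, 3,4,5-tris(benzyloxy)benzoic acid and (−)-epicatechin are taken as purchased; in step 2 the ProPhenol antipode is the one that gives the R carbinol (written as (R,R), to be swapped if a Mosher ester check of the product shows the opposite sense).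

**Route**

Step 1
Reactants: 1 2,4,6-trihydroxybenzaldehyde
Product: 2 2,4-bis(benzyloxy)-6-hydroxybenzaldehyde
Conditions: BnBr (2.1 equiv), K2CO3, DMF, 0 °C to rt
Reagents that add atoms: benzyl bromide, BrCc1ccccc1
Why: Williamson etherification under weak base alkylates the para phenol and one ortho phenol, while the remaining ortho phenol, locked in a hydrogen bond to the aldehyde, should stay free as is usual for 2,4,6-trihydroxyaryl carbonyl compounds.

Step 2
Reactants: 3 3,4,5-tris(benzyloxy)benzaldehyde; 4 ethynyltrimethylsilane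
Product: 6 (R)-1-[3,4,5-tris(benzyloxy)phenyl]prop-2-yn-1-ol, via silyl alkynol 5 (not isolated)
Conditions: Me2Zn, (R,R)-ProPhenol (20 mol %), Ph3P=O (40 mol %), toluene, 0 °C; then MeOH, K2CO3 (0.2 equiv), rt
Reagents that add atoms: none
Why: Dinuclear zinc–ProPhenol catalysed enantioselective alkynylation of an aryl aldehyde, in which the chiral catalyst selects the aldehyde face and so sets the carbinol centre, followed by base-catalysed methanolysis of the C–Si bond in the same flask.

Step 3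
Reactants: 2 2,4-bis(benzyloxy)-6-hydroxybenzaldehyde; 6 (R)-1-[3,4,5-tris(benzyloxy)phenyl]prop-2-yn-1-ol
Product: 7 2,4-bis(benzyloxy)-6-{[(1S)-1-[3,4,5-tris(benzyloxy)phenyl]prop-2-yn-1-yl]oxy}benzaldehyde
Conditions: PPh3, DIAD, toluene, 0 °C to rt
Reagents that add atoms: none
Why: Mitsunobu etherification, in which the acidic chelated phenol of 2 should displace the activated propargylic oxygen of 6 with inversion (R alcohol to S ether, the future C2'), the 3,4,5-trioxygenated aryl group being too poor a cation stabiliser to open an ionising, racemising path in toluene.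

Step 4
Reactants: 7 2,4-bis(benzyloxy)-6-{[(1S)-1-[3,4,5-tris(benzyloxy)phenyl]prop-2-yn-1-yl]oxy}benzaldehyde
Product: 8 1,5-bis(benzyloxy)-2-ethenyl-3-{[(1S)-1-[3,4,5-tris(benzyloxy)phenyl]prop-2-yn-1-yl]oxy}benzene
Conditions: Ph3PCH3Br, KOt-Bu (1.0 equiv to the salt), THF, 0 °C to rt
Reagents that add atoms: methylenetriphenylphosphorane (made from Ph3PCH3Br and KOt-Bu), C=P(c1ccccc1)(c1ccccc1)c1ccccc1
Why: Wittig methylenation with the non-stabilised ylide, which attacks the hindered electron-rich aldehyde but is not basic enough to deprotonate the alkyne or the C2' hydrogen, so the stereocentre is kept.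

Step 5
Reactants: 8 1,5-bis(benzyloxy)-2-ethenyl-3-{[(1S)-1-[3,4,5-tris(benzyloxy)phenyl]prop-2-yn-1-yl]oxy}benzene; 9 3,4,5-tris(benzyloxy)benzoic acid
Product: 10 (3R)-3-[3,5-bis(benzyloxy)-2-ethenylphenoxy]-3-[3,4,5-tris(benzyloxy)phenyl]prop-1-en-2-yl 3,4,5-tris(benzyloxy)benzoate
Conditions: [RuCl2(p-cymene)]2 (2 mol %), P(2-furyl)3 (4 mol %), Na2CO3 (5 mol %), toluene, 50 °C
Reagents that add atoms: none
Why: Ruthenium-catalysed Markovnikov hydro-acyloxylation of a terminal alkyne (carboxylate attack at the internal carbon of the ruthenium-bound alkyne) should give the 1-acyloxyvinyl group directly, bringing in the gallate as an enol ester under neutral conditions that leave C2' and the styrene alone.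

Step 6
Reactants: 10 (3R)-3-[3,5-bis(benzyloxy)-2-ethenylphenoxy]-3-[3,4,5-tris(benzyloxy)phenyl]prop-1-en-2-yl 3,4,5-tris(benzyloxy)benzoate
Product: 11 (2R)-5,7-bis(benzyloxy)-2-[3,4,5-tris(benzyloxy)phenyl]-2H-chromen-3-yl 3,4,5-tris(benzyloxy)benzoate
Conditions: second-generation Grubbs catalyst [RuCl2(=CHPh)(H2IMes)(PCy3)] (5–10 mol %), toluene (0.005 M), 60 °C, argon sparge
Reagents that add atoms: none
Why: Ring-closing olefin metathesis by the metallacyclobutane mechanism: the catalyst should load on the only monosubstituted alkene, the styrene at C4', and the resulting benzylidene is captured intramolecularly by the 1,1-disubstituted enol-ester alkene, releasing the methylidene and, overall, ethylene. The closest known reactions are ring-closing metatheses of styrenes with enol ethers, silyl enol ethers and enamides (giving benzofurans, 4H-chromenes and indoles) and of 2-vinylphenyl allyl ethers (giving 2H-chromenes). Ring F is closed in the six-membered ring-closing mode by forming C3'=C4', at the oxidation level of a flav-3-en-3-yl gallate that already carries the ester the target needs. No stereocentre is made; C2' passes through unchanged because the step is neutral, and the new trisubstituted enol-ester alkene is what lets step 7 set C3'. The step needs chemoselectivity for ring closure over styrene homodimerisation and over a heteroatom-carbene dead end; high dilution, the favoured six-membered ring, and initiation at the styrene (so that ruthenium leaves on the CH2 terminus and not on the acyloxy-bearing carbon) should secure it.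

Step 7
Reactants: 11 (2R)-5,7-bis(benzyloxy)-2-[3,4,5-tris(benzyloxy)phenyl]-2H-chromen-3-yl 3,4,5-tris(benzyloxy)benzoate
Product: 12 (2R,3R)-5,7-bis(benzyloxy)-2-[3,4,5-tris(benzyloxy)phenyl]chroman-3-yl 3,4,5-tris(benzyloxy)benzoate (octa-O-benzyl-(−)-epigallocatechin gallate)
Conditions: [Rh(nbd)(dppb)]BF4 (5 mol %), H2 (20 bar), CH2Cl2, rt
Reagents that add atoms: none
Why: Chelation-assisted homogeneous rhodium hydrogenation of an enol ester: allylic 1,2-strain with the C3' ester should hold the C2' aryl pseudoaxial, so that syn addition of H2 takes place on the opposite face and sets C3' as R (2,3-cis), while benzyl ethers and the ester are inert to this catalyst.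

Step 8
Reactants: 13 (−)-epicatechin
Product: 14 5,7,3',4'-tetra-O-benzyl-(−)-epicatechin
Conditions: BnBr (4.2 equiv), K2CO3, DMF, 0 °C to rt
Reagents that add atoms: benzyl bromide, BrCc1ccccc1
Why: Williamson etherification of the four phenols, the secondary C3 alcohol being too weakly acidic to be alkylated with K2CO3.

Step 9
Reactants: 14 5,7,3',4'-tetra-O-benzyl-(−)-epicatechin
Product: 15 5,7,3',4'-tetra-O-benzyl-4β-(2-ethoxyethoxy)-(−)-epicatechin (2,3-cis, 3,4-trans)
Conditions: DDQ (2 equiv), 2-ethoxyethanol, CH2Cl2, rt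
Reagents that add atoms: 2-ethoxyethanol, CCOCCO
Why: DDQ benzylic oxidation: hydride abstraction at C4 gives a cation stabilised by ring A that the alcohol should trap anti to the C3 hydroxyl, setting the 4β (3,4-trans) ether as is known for benzylated epicatechin.

Step 10
Reactants: 15 5,7,3',4'-tetra-O-benzyl-4β-(2-ethoxyethoxy)-(−)-epicatechin; 9 3,4,5-tris(benzyloxy)benzoic acid
Product: 16 5,7,3',4'-tetra-O-benzyl-4β-(2-ethoxyethoxy)-(−)-epicatechin 3-O-[3,4,5-tris(benzyloxy)benzoate]
Conditions: DCC, DMAP, CH2Cl2, rt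
Reagents that add atoms: none
Why: Steglich esterification (DCC activation, DMAP acyl transfer) of the hindered secondary C3 alcohol, with no change at C2, C3 or C4.

Step 11
Reactants: 16 5,7,3',4'-tetra-O-benzyl-4β-(2-ethoxyethoxy)-(−)-epicatechin 3-O-[3,4,5-tris(benzyloxy)benzoate]; 12 octa-O-benzyl-(−)-epigallocatechin gallate
Product: 17 pentadeca-O-benzyl ether of the target (perbenzylated epicatechin 3-O-gallate-(4β→8)-epigallocatechin 3-O-gallate)
Conditions: TMSOTf (0.2 equiv), CH2Cl2, −78 °C; 12 in excess (3 equiv, excess recovered)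
Reagents that add atoms: none
Why: Lewis-acid Friedel–Crafts alkylation through the flavan-4-yl cation: ionisation of the C4 ether is assisted by the C3 gallate carbonyl on the α face, so ring D should attack from the β face (3,4-trans, C4 set as in the target) through C8', the position ortho to O1' that benzylated flavan-3-ol nucleophiles normally use, and the excess of 12 suppresses self-condensation of 16.

Step 12
Reactants: 17 pentadeca-O-benzyl ether of the target
Product: 18 (−)-epicatechin 3-O-gallate-(4β→8)-(−)-epigallocatechin 3-O-gallate (target)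
Conditions: H2 (1 atm), Pd(OH)2/C, THF–MeOH–H2O, rt
Reagents that add atoms: none
Why: Hydrogenolysis of the fifteen benzyl ethers over Pd(OH)2/C, conditions under which the gallate esters, the flavan C–O bonds and the five stereocentres are left as they are.

**Compound list**

1 | 2,4,6-trihydroxybenzaldehyde | O=Cc1c(O)cc(O)cc1O | starting material
2 | 2,4-bis(benzyloxy)-6-hydroxybenzaldehyde | O=Cc1c(O)cc(OCc2ccccc2)cc1OCc1ccccc1 | intermediate
3 | 3,4,5-tris(benzyloxy)benzaldehyde | O=Cc1cc(OCc2ccccc2)c(OCc2ccccc2)c(OCc2ccccc2)c1 | starting material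
4 | ethynyltrimethylsilane | C#C[Si](C)(C)C | starting material
5 | (S)-1-[3,4,5-tris(benzyloxy)phenyl]-3-(trimethylsilyl)prop-2-yn-1-ol (silyl alkynol) | O[C@H](C#C[Si](C)(C)C)c1cc(OCc2ccccc2)c(OCc2ccccc2)c(OCc2ccccc2)c1 | intermediate
6 | (R)-1-[3,4,5-tris(benzyloxy)phenyl]prop-2-yn-1-ol | O[C@H](C#C)c1cc(OCc2ccccc2)c(OCc2ccccc2)c(OCc2ccccc2)c1 | intermediate
7 | 2,4-bis(benzyloxy)-6-{[(1S)-1-[3,4,5-tris(benzyloxy)phenyl]prop-2-yn-1-yl]oxy}benzaldehyde | O=Cc1c(O[C@@H](C#C)c2cc(OCc3ccccc3)c(OCc3ccccc3)c(OCc3ccccc3)c2)cc(OCc2ccccc2)cc1OCc1ccccc1 | intermediate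
8 | 1,5-bis(benzyloxy)-2-ethenyl-3-{[(1S)-1-[3,4,5-tris(benzyloxy)phenyl]prop-2-yn-1-yl]oxy}benzene | C=Cc1c(O[C@@H](C#C)c2cc(OCc3ccccc3)c(OCc3ccccc3)c(OCc3ccccc3)c2)cc(OCc2ccccc2)cc1OCc1ccccc1 | intermediate
9 | 3,4,5-tris(benzyloxy)benzoic acid | OC(=O)c1cc(OCc2ccccc2)c(OCc2ccccc2)c(OCc2ccccc2)c1 | starting material
10 | (3R)-3-[3,5-bis(benzyloxy)-2-ethenylphenoxy]-3-[3,4,5-tris(benzyloxy)phenyl]prop-1-en-2-yl 3,4,5-tris(benzyloxy)benzoate | C=Cc1c(O[C@@H](C(=C)OC(=O)c2cc(OCc3ccccc3)c(OCc3ccccc3)c(OCc3ccccc3)c2)c2cc(OCc3ccccc3)c(OCc3ccccc3)c(OCc3ccccc3)c2)cc(OCc2ccccc2)cc1OCc1ccccc1 | intermediate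
11 | (2R)-5,7-bis(benzyloxy)-2-[3,4,5-tris(benzyloxy)phenyl]-2H-chromen-3-yl 3,4,5-tris(benzyloxy)benzoate | O=C(OC1=Cc2c(OCc3ccccc3)cc(OCc3ccccc3)cc2O[C@@H]1c1cc(OCc2ccccc2)c(OCc2ccccc2)c(OCc2ccccc2)c1)c1cc(OCc2ccccc2)c(OCc2ccccc2)c(OCc2ccccc2)c1 | intermediate
12 | (2R,3R)-5,7-bis(benzyloxy)-2-[3,4,5-tris(benzyloxy)phenyl]chroman-3-yl 3,4,5-tris(benzyloxy)benzoate (octa-O-benzyl-(−)-epigallocatechin gallate) | O=C(O[C@@H]1Cc2c(OCc3ccccc3)cc(OCc3ccccc3)cc2O[C@@H]1c1cc(OCc2ccccc2)c(OCc2ccccc2)c(OCc2ccccc2)c1)c1cc(OCc2ccccc2)c(OCc2ccccc2)c(OCc2ccccc2)c1 | intermediate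
13 | (−)-epicatechin, (2R,3R) | O[C@@H]1Cc2c(O)cc(O)cc2O[C@@H]1c1ccc(O)c(O)c1 | starting material
14 | 5,7,3',4'-tetra-O-benzyl-(−)-epicatechin | O[C@@H]1Cc2c(OCc3ccccc3)cc(OCc3ccccc3)cc2O[C@@H]1c1ccc(OCc2ccccc2)c(OCc2ccccc2)c1 | intermediate
15 | 5,7,3',4'-tetra-O-benzyl-4β-(2-ethoxyethoxy)-(−)-epicatechin (2,3-cis, 3,4-trans) | O[C@@H]1[C@@H](OCCOCC)c2c(OCc3ccccc3)cc(OCc3ccccc3)cc2O[C@@H]1c1ccc(OCc2ccccc2)c(OCc2ccccc2)c1 | intermediate
16 | 5,7,3',4'-tetra-O-benzyl-4β-(2-ethoxyethoxy)-(−)-epicatechin 3-O-[3,4,5-tris(benzyloxy)benzoate] | O=C(O[C@@H]1[C@@H](OCCOCC)c2c(OCc3ccccc3)cc(OCc3ccccc3)cc2O[C@@H]1c1ccc(OCc2ccccc2)c(OCc2ccccc2)c1)c1cc(OCc2ccccc2)c(OCc2ccccc2)c(OCc2ccccc2)c1 | intermediate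
17 | pentadeca-O-benzyl ether of the target: 5,7,3',4'-tetra-O-benzyl-3-O-[3,4,5-tris(benzyloxy)benzoyl]-(−)-epicatechin-(4β→8)-5,7,3',4',5'-penta-O-benzyl-3-O-[3,4,5-tris(benzyloxy)benzoyl]-(−)-epigallocatechin | O=C(O[C@@H]1[C@@H](c2c(OCc4ccccc4)cc(OCc4ccccc4)c3c2O[C@H](c2cc(OCc4ccccc4)c(OCc4ccccc4)c(OCc4ccccc4)c2)[C@H](OC(=O)c2cc(OCc4ccccc4)c(OCc4ccccc4)c(OCc4ccccc4)c2)C3)c2c(OCc3ccccc3)cc(OCc3ccccc3)cc2O[C@@H]1c1ccc(OCc2ccccc2)c(OCc2ccccc2)c1)c1cc(OCc2ccccc2)c(OCc2ccccc2)c(OCc2ccccc2)c1 | intermediate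
18 | (−)-epicatechin 3-O-gallate-(4β→8)-(−)-epigallocatechin 3-O-gallate | O=C(O[C@@H]1[C@@H](c2c(O)cc(O)c3c2O[C@H](c2cc(O)c(O)c(O)c2)[C@H](OC(=O)c2cc(O)c(O)c(O)c2)C3)c2c(O)cc(O)cc2O[C@@H]1c1ccc(O)c(O)c1)c1cc(O)c(O)c(O)c1 | target

**Step count and risks**

Total step count: 12. Longest linear sequence: 8 steps (step 1 or step 2, then steps 3, 4, 5, 6, 7, 11 and 12).

The three steps most likely to fail:

Step 5. Risk: the ruthenium catalyst may divert the 1,7-enyne into cycloisomerisation, or add the acid with the wrong regiochemistry through a vinylidene path. Fallback: setting out from 8, a copper-catalysed α-selective protoboration of the terminal alkyne ((SIMes)CuCl, NaOt-Bu, B2pin2, MeOH, THF) should give the 1-borylvinyl ether, alkenyl boronate F1; an oxidative Chan–Lam-type C–O coupling of F1 with acid 9 (Cu(OAc)2, Et3N, molecular sieves, air, CH2Cl2) then gives the enol gallate, and the route is rejoined at 10.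

Step 6. Risk: the catalyst may stall, either by chelation on the doubly ortho-oxygenated styrene or by slow engagement of the hindered acyloxy-substituted alkene, so that dimerisation or alkene migration takes over. Fallback: setting out from 8, semi-hydrogenation of the alkyne (H2, Pd/CaCO3 poisoned with Pb(OAc)2 and quinoline) gives the bis-alkene, diene F2, whose ordinary ring-closing metathesis with the same ruthenium catalyst gives the 2-aryl-2H-chromene, flav-3-ene F3. Hydroboration–oxidation (BH3·THF; then NaOH, H2O2) anti to the C2' aryl gives the 2,3-trans alcohol F4, Dess–Martin oxidation gives the flavan-3-one F5, and LiBH(s-Bu)3 at −78 °C delivers hydride anti to the aryl to give the 2,3-cis alcohol F6. Steglich esterification of F6 with acid 9 (DCC, DMAP) rejoins the route at 12.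

Step 7. Risk: poor facial selectivity or slow hydrogen uptake at the trisubstituted, arene-conjugated enol ester. Fallback: setting out from 11, MeLi (2 equiv, THF, −78 °C) cleaves the enol ester to the regiodefined lithium enolate F7, and protonation at −78 °C with AcOH gives the flavan-3-one F5 without touching C2'. Reduction with LiBH(s-Bu)3 gives the 2,3-cis alcohol F6, and esterification with acid 9 (DCC, DMAP) rejoins the route at 12.

**Further compounds**

F1 | step 5 | 1,5-bis(benzyloxy)-2-ethenyl-3-{[(1S)-2-(4,4,5,5-tetramethyl-1,3,2-dioxaborolan-2-yl)-1-[3,4,5-tris(benzyloxy)phenyl]prop-2-en-1-yl]oxy}benzene (alkenyl boronate) | C=Cc1c(O[C@@H](C(=C)B2OC(C)(C)C(C)(C)O2)c2cc(OCc3ccccc3)c(OCc3ccccc3)c(OCc3ccccc3)c2)cc(OCc2ccccc2)cc1OCc1ccccc1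
F2 | step 6 | 1,5-bis(benzyloxy)-2-ethenyl-3-{[(1S)-1-[3,4,5-tris(benzyloxy)phenyl]prop-2-en-1-yl]oxy}benzene (diene) | C=Cc1c(O[C@@H](C=C)c2cc(OCc3ccccc3)c(OCc3ccccc3)c(OCc3ccccc3)c2)cc(OCc2ccccc2)cc1OCc1ccccc1
F3 | step 6 | (2S)-5,7-bis(benzyloxy)-2-[3,4,5-tris(benzyloxy)phenyl]-2H-chromene (flav-3-ene) | C1=Cc2c(OCc3ccccc3)cc(OCc3ccccc3)cc2O[C@@H]1c1cc(OCc2ccccc2)c(OCc2ccccc2)c(OCc2ccccc2)c1
F4 | step 6 | (2R,3S)-5,7-bis(benzyloxy)-2-[3,4,5-tris(benzyloxy)phenyl]chroman-3-ol (2,3-trans alcohol) | O[C@H]1Cc2c(OCc3ccccc3)cc(OCc3ccccc3)cc2O[C@@H]1c1cc(OCc2ccccc2)c(OCc2ccccc2)c(OCc2ccccc2)c1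
F5 | step 6 | (2R)-5,7-bis(benzyloxy)-2-[3,4,5-tris(benzyloxy)phenyl]chroman-3-one (flavan-3-one) | O=C1Cc2c(OCc3ccccc3)cc(OCc3ccccc3)cc2O[C@@H]1c1cc(OCc2ccccc2)c(OCc2ccccc2)c(OCc2ccccc2)c1
F6 | step 6 | (2R,3R)-5,7-bis(benzyloxy)-2-[3,4,5-tris(benzyloxy)phenyl]chroman-3-ol (2,3-cis alcohol, penta-O-benzyl-(−)-epigallocatechin) | O[C@@H]1Cc2c(OCc3ccccc3)cc(OCc3ccccc3)cc2O[C@@H]1c1cc(OCc2ccccc2)c(OCc2ccccc2)c(OCc2ccccc2)c1
F7 | step 7 | lithium (2R)-5,7-bis(benzyloxy)-2-[3,4,5-tris(benzyloxy)phenyl]-2H-chromen-3-olate (lithium enolate) | [Li+].[O-]C1=Cc2c(OCc3ccccc3)cc(OCc3ccccc3)cc2O[C@@H]1c1cc(OCc2ccccc2)c(OCc2ccccc2)c(OCc2ccccc2)c1
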